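## Analysis of the target

Target 29 is the ether between the C7 phenol oxygen of isofraxidin (14) and the primary carbon C11 of a bicyclic C15 terpenoid unit. Numbering used throughout: C11 is the OCH2 carbon; ring B is C9, C8, C7, C6, C5, C10 with a C7=C8 double bond and the C8 methyl; ring A is C10, C1=C2, C3(=O), C4(CH3)2, C5, a 4,4-dimethylcyclohex-2-enone. There are three contiguous stereocentres, C5 (S), C10 (R, quaternary, angular methyl) and C9 (S). H5 and the C10 methyl lie on opposite faces (trans ring fusion). C11 is trans to the C10 methyl, so the aryloxymethyl arm is pseudoaxial on ring B, cis to C1 and trans to the C4 branch on C5. The sensitive groups are the coumarin lactone and its C3=C4 bond (hard nucleophiles, alkoxides, oxidants), the ring A enone, and the C7=C8 alkene, which strong acid could shift to C8=C9 and so make the ether allylic and ionisable. Any intermediate with a carbonyl at C8 is a β-aryloxy ketone that can expel the phenoxide. The synthesis is hard because quaternary C10 sits between two stereocentres, C11 must take the more crowded axial position, and an O–C11 bond made by displacement would require a phenol flanked by two methoxy groups to attack a β-branched primary carbon. The strategy rests on C9 and C10 being neighbours in ring B: with a carbonyl at C8 they are the α- and β-carbons of a 3-methylcyclohex-2-enone that already carries the C5 branch. C1 can then enter at C10 as a nucleophile and C11, with its aryl ether already attached, at C9 as an electrophile. The C8 carbonyl afterwards serves to install C8–CH3 and C7=C8, and C1 with a masked C2–C3 methyl ketone closes ring A.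

## Retrosynthetic reasoning

**29 to 27.** Ring A is opened at C1=C2, the aldol-condensation retron of the enone. The cut is unambiguous: in keto aldehyde 27 the C3 ketone has quaternary C4 on one side, so only the C2 methyl can enolise, and the C1 aldehyde sits on quaternary C10 and cannot. The forward reaction must close a six-membered ring and lose water without strong acid (C7=C8) or alkoxide (lactone).

**27 to 26.** The methyl ketone is masked as the dioxolane in 26, because organometallics and a strong amide base are used before ring A is closed.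

**26 to 25.** The C8–CH3 bond is cut to give enol triflate 25. A cross-coupling at an enol triflate fixes the double bond at C7=C8 and turns the carbonyl that served the key step into the alkene of the target.

**25 to 23.** The C1 aldehyde is traced to a vinyl group by excision of one carbon. A vinyl group is the simplest C1 nucleophile that a cuprate can deliver to a β,β-disubstituted enone. Cleaving it while C7=C8 is still an electron-poor enol triflate leaves only one reactive alkene.

**23 to 21.** The enol triflate comes from C8 ketone 21 by kinetic enolisation towards C7, the only unhindered α-position. This is placed directly after the key step so that the β-aryloxy ketone is short-lived.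

**21 to 13 + 19 + 18 (key disconnection).** The C1–C10 and C9–C11 bonds are cut together. This returns enone 13, vinylmagnesium bromide 19 and aryloxymethyl chloride 18. Two bonds, the quaternary centre, the C9 stereocentre and the complete aryl ether are gained in one operation, and the only stereocentre needed beforehand is C5. The forward reaction must add vinyl trans to the C5 branch and alkylate C9 trans to the C10 methyl.

**18 to 17 to 14 + 15.** The C11–Cl bond comes from O,S-acetal 17, and the O–C11 bond is made on isofraxidin 14 with chloromethyl methyl sulfide 15. The hindered phenol thus attacks an unhindered one-carbon electrophile instead of a neopentyl-like terpenoid carbon.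

**13 to 12.** The C8 carbonyl is removed to the allylic methylene of cyclohexene 12. C8 is the only allylic CH2 of that alkene, so allylic oxidation is regiodefined.

**12 to 11 to 8.** The dioxolane comes from methyl ketone 11, and the C2–C3 bond of 11 from carboxylic acid 8 and a methyl organolithium.

**8 to 4.** The C4–C5 bond, between a ring stereocentre and a quaternary carbon, is cut as an Ireland–Claisen retron. An alkylation cannot make this bond because the electrophile would be tertiary. The sigmatropic shift forms it intramolecularly and transfers a C–O stereocentre to C5.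

**4 to 2 + 3, 2 to 1.** Ester 4 comes from allylic alcohol 2 and isobutyryl chloride 3. Alcohol 2 comes from the achiral enone 1 by a catalytic enantioselective carbonyl reduction, the only step in which absolute configuration is introduced.

## Alternatives that were turned down

**Alternative 1:** The arene of the coumarin is disconnected instead of the terpenoid. Heating cyclobutenone A2, a 4-alkenyl-4-methoxycyclobutenone carrying the complete terpenyl alkoxy group, would open the four-membered ring to a dienylketene. A 6π closure and enolisation would then give the tetraoxygenated phenol acetal A1.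
- In its favour: the terpenyl–O bond is made by alkoxide exchange on a four-membered-ring ester, which is easier than any C-alkylation, and the key step is thermal and neutral. On this point it is stronger than the chosen route, which depends on an enolate accepting an aryloxymethyl chloride.
- Against it: the whole bicyclic alcohol with its C5/C10/C9 triad must exist beforehand, so the real problem of the target is untouched.
- The alkenyl metal can add to either carbonyl of the unsymmetrical diester, which would put the terpenyl ether at the wrong arene position in part of the material.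
- After A1 the pyranone ring still has to be built and the C3 ketal removed, so many steps are spent remaking an arene that 14 supplies complete.
- The chosen strategy uses 14 intact and sets C9 and C10 in the step that attaches it.

**Alternative 2:** Ring B is disconnected at C8–C9. A tin hydride chain would turn the C8 vinyl iodide of A4 into a vinyl radical that adds 6-exo to C9 of an aryl enol ether. The α-aryloxy radical at C11 would take a hydrogen atom and give A3, the 1,2-dihydro target.
- In its favour: ring B and C9 arise in one neutral step, the coumarin travels as a robust enol ether, and the C5/C10 pair could be bought with a ring A building block. It is stronger than the chosen route in not needing a hindered conjugate addition.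
- Against it: the chair-like exo transition state prefers the enol ether pseudo-equatorial, which would give equatorial C11. That is the C9 epimer; the target needs the axial arm.
- The coumarin C3=C4 bond is itself a radical acceptor, and the vinyl radical can abstract hydrogen from C1 or the C10 methyl.
- The aryl enol ether of a neopentyl aldehyde with a hindered phenol is not easy to make.
- A3 still lacks C1=C2, so a ketone dehydrogenation must follow in the presence of an electron-rich arene.
- The chosen strategy sets C9 by a substrate bias that points the right way and reaches the enone directly by condensation.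

**Alternative 3:** Ring B is disconnected at C5–C6 and C9–C10. Dienyl ether A7 and enal A6 would combine under a chiral cationic oxazaborolidine Lewis acid to give A5, which is the same compound as 27.
- In its favour: it is far shorter and fully convergent. Three stereocentres, ring B and the C7=C8 alkene come from one catalytic step, and only the ring A closure remains. On step economy it is clearly stronger than the chosen route.
- Against it: A6 is an α-methyl enal with a quaternary carbon on its β-carbon and a second Lewis-basic ketone, a very poor dienophile.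
- α-Methyl enals prefer the exo-formyl mode, which with the (E)-diene places C11 cis to the C10 methyl. The target needs the endo-formyl outcome.
- The C8 methyl and the C9 arm of A7 direct regiochemistry in opposite senses.
- A7 is a dienylic aryl ether that a strong Lewis acid can ionise.
- The chosen strategy reaches 27 in more steps, but each stereocentre is set by a steric effect of the C5 branch that matches the target, and no strong Lewis acid meets the ether.

Key step: step 9

Assumption: the (S)-configured oxazaborolidine is taken to give the (R)-alcohol 2, by the usual model with the α-methylalkenyl arm as the larger group; if the sense were opposite, the enantiomeric catalyst would be used and nothing else changes.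

## Route

Step 1
Reactants: 1 2-methylcyclohex-2-en-1-one
Product: 2 (1R)-2-methylcyclohex-2-en-1-ol
Conditions: (S)-1-methyl-3,3-diphenyltetrahydro-1H,3H-pyrrolo[1,2-c][1,3,2]oxazaborole [(S)-Me-CBS] (0.1 equiv), BH3·SMe2, THF, −20 °C; MeOH, then aqueous work-up
Reagents that add atoms: none
Why: Corey–Bakshi–Shibata reduction; the catalyst–borane complex binds the carbonyl lone pair anti to the α-methylalkenyl arm and delivers hydride to one face, giving the (R)-carbinol with 1,2-selectivity; this centre is the source of all absolute configuration.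

Step 2
Reactants: 2 (1R)-2-methylcyclohex-2-en-1-ol; 3 2-methylpropanoyl chloride
Product: 4 (1R)-2-methylcyclohex-2-en-1-yl 2-methylpropanoate
Conditions: pyridine, 4-(dimethylamino)pyridine (0.05 equiv), CH2Cl2, 0 °C → rt
Reagents that add atoms: none
Why: Acylation of a secondary allylic alcohol under nucleophilic catalysis; the C–O stereocentre is not involved.

Step 3
Reactants: 4 (1R)-2-methylcyclohex-2-en-1-yl 2-methylpropanoate
Product: 8 2-methyl-2-[(1S)-2-methylcyclohex-2-en-1-yl]propanoic acid, via lithium ester enolate 5 (not isolated), via silyl ketene acetal 6 (not isolated), via trimethylsilyl ester 7 (not isolated)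
Conditions: LiN(i-Pr)2 (1.2 equiv), THF, −78 °C; Me3SiCl/Et3N, −78 °C → rt, then 65 °C; 1 M HCl
Reagents that add atoms: none
Why: Ireland–Claisen rearrangement; the symmetrical ketene acetal has no E/Z issue, and the suprafacial [3,3] shift forms C4–C5 on the ring face that carried the ester oxygen, so the carbinol configuration should be transferred completely to C5 while quaternary C4 is formed.

Step 4
Reactants: 8 2-methyl-2-[(1S)-2-methylcyclohex-2-en-1-yl]propanoic acid
Product: 11 3-methyl-3-[(1S)-2-methylcyclohex-2-en-1-yl]butan-2-one, via lithium carboxylate 9 (not isolated), via dilithium gem-diolate 10 (not isolated)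
Conditions: MeLi (2.5 equiv), Et2O, 0 °C → rt; reverse quench into cold 1 M HCl
Reagents that add atoms: methyllithium [Li]C
Why: Methyl ketone synthesis from a carboxylic acid; the dilithium gem-diolate cannot accept a third equivalent and collapses to the ketone only on acidic quench, which suits an α-quaternary acid.

Step 5
Reactants: 11 3-methyl-3-[(1S)-2-methylcyclohex-2-en-1-yl]butan-2-one
Product: 12 2-methyl-2-{2-[(1S)-2-methylcyclohex-2-en-1-yl]propan-2-yl}-1,3-dioxolane
Conditions: Me3SiOCH2CH2OSiMe3 (2 equiv), Me3SiOTf (0.1 equiv), CH2Cl2, −78 → 0 °C; pyridine quench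
Reagents that add atoms: 1,2-bis(trimethylsilyloxy)ethane C[Si](C)(C)OCCO[Si](C)(C)C
Why: Noyori ketalisation; formation of the disiloxane makes it irreversible and effective for a hindered ketone at low temperature, without a hot Brønsted acid that could move the ring alkene to C5=C10 and erase the stereocentre.

Step 6
Reactants: 12 2-methyl-2-{2-[(1S)-2-methylcyclohex-2-en-1-yl]propan-2-yl}-1,3-dioxolane
Product: 13 (4S)-3-methyl-4-[2-(2-methyl-1,3-dioxolan-2-yl)propan-2-yl]cyclohex-2-en-1-one
Conditions: CrO3 (15 equiv), 3,5-dimethylpyrazole (15 equiv), CH2Cl2, −20 °C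
Reagents that add atoms: chromium trioxide O=[Cr](=O)=O
Why: Allylic oxidation with the CrO3–dimethylpyrazole complex; C8 is the only allylic methylene (the other allylic sites are the hindered tertiary C5–H and the methyl), so the β-methyl enone should form with C5 untouched under these non-basic conditions.

Step 7
Reactants: 14 7-hydroxy-6,8-dimethoxy-2H-chromen-2-one (isofraxidin); 15 chloromethyl methyl sulfide
Product: 17 6,8-dimethoxy-7-[(methylsulfanyl)methoxy]-2H-chromen-2-one, via sodium phenoxide 16 (not isolated)
Conditions: NaH (1.1 equiv), DMF, 0 °C; 15 (1.3 equiv), NaI (0.1 equiv), rt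
Reagents that add atoms: none
Why: Williamson-type O-alkylation with a reactive α-chloro sulfide (iodide catalysis); the phenoxide, although flanked by two methoxy groups, meets an unhindered CH2 electrophile, and the lactone is inert to phenoxide.

Step 8
Reactants: 17 6,8-dimethoxy-7-[(methylsulfanyl)methoxy]-2H-chromen-2-one
Product: 18 7-(chloromethoxy)-6,8-dimethoxy-2H-chromen-2-one
Conditions: SO2Cl2 (1.05 equiv), CH2Cl2, −78 → 0 °C; volatiles removed, used crude
Reagents that add atoms: sulfuryl chloride O=S(=O)(Cl)Cl
Why: Chlorinolysis of an O,S-acetal; S-chlorination gives a chlorosulfonium ion that loses methanesulfenyl chloride and is captured by chloride at carbon, the standard preparation of aryl chloromethyl ethers; low temperature and one equivalent should avoid ring chlorination.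

Step 9
Reactants: 13 (4S)-3-methyl-4-[2-(2-methyl-1,3-dioxolan-2-yl)propan-2-yl]cyclohex-2-en-1-one; 19 vinylmagnesium bromide; 18 7-(chloromethoxy)-6,8-dimethoxy-2H-chromen-2-one
Product: 21 (2S,3R,4S)-2-{[(6,8-dimethoxy-2-oxo-2H-chromen-7-yl)oxy]methyl}-3-ethenyl-3-methyl-4-[2-(2-methyl-1,3-dioxolan-2-yl)propan-2-yl]cyclohexan-1-one, via bromomagnesium enolate 20 (not isolated)
Conditions: 13 (1.05 equiv), CuBr·SMe2 (0.3 equiv), 19 (1.0 equiv, slow addition), THF/Me2S, −60 → −30 °C; then DMPU, 18 (1.3 equiv), −78 → −30 °C; pH 7 buffer
Reagents that add atoms: none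
Why: Copper-catalysed conjugate addition followed by enolate alkylation in one flask, the closest known reaction type being the tandem 1,4-addition/α-alkylation of cyclohexenones with α-chloro ethers as electrophiles. The vinyl cuprate from 19 and CuBr·SMe2 π-complexes the enone, adds at C10 through a trivalent-copper intermediate and reductively eliminates to the regiodefined enolate 20 (C1–C10 bond), which then displaces chloride from 18 at C9 in an SN2 step (C9–C11 bond); no ring is closed. C10 is controlled by the C5 branch: A(1,2) strain with the C10 methyl holds that tert-alkyl group pseudoaxial in 13, so the cuprate enters axially on the other face and the vinyl group ends trans to it. C9 is controlled by the same group: in the enolate conformer with the C5 branch equatorial the C10 methyl is axial and chair-like axial attack anti to it meets only H5, whereas in the other conformer the axial C5 branch blocks the opposite face of C9 in a 1,3-diaxial sense, so C11 should enter trans to both the C5 branch and the C10 methyl. Chemoselectivity rests on 19 being the limiting reagent, so that no vinyl metal is left when 18 is added and the lactone meets only the enolate. C- over O-alkylation is favoured by the tightly bound magnesium counter-ion and by the SN2 character of an aryloxymethyl chloride, whose oxygen stabilises a cation poorly. Low temperature and a buffered quench should keep the axial C9 epimer and prevent loss of aryloxide from the β-aryloxy ketone.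

Step 10
Reactants: 21 (2S,3R,4S)-2-{[(6,8-dimethoxy-2-oxo-2H-chromen-7-yl)oxy]methyl}-3-ethenyl-3-methyl-4-[2-(2-methyl-1,3-dioxolan-2-yl)propan-2-yl]cyclohexan-1-one
Product: 23 (4S,5R,6S)-6-{[(6,8-dimethoxy-2-oxo-2H-chromen-7-yl)oxy]methyl}-5-ethenyl-5-methyl-4-[2-(2-methyl-1,3-dioxolan-2-yl)propan-2-yl]cyclohex-1-en-1-yl trifluoromethanesulfonate, via potassium enolate 22 (not isolated)
Conditions: KN(SiMe3)2 (1.1 equiv), THF, −78 °C; PhNTf2 (1.2 equiv), −78 → −40 °C; aqueous NH4Cl, dilute HCl wash
Reagents that add atoms: N-phenylbis(trifluoromethanesulfonimide) O=S(=O)(N(c1ccccc1)S(=O)(=O)C(F)(F)F)C(F)(F)F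
Why: Kinetic enolisation and O-sulfonylation; the bulky amide removes a C7 proton because C9–H is tertiary and next to quaternary C10, so the C7=C8 enol triflate forms, the β-aryloxy ketone is removed at once, and C9 is never deprotonated.

Step 11
Reactants: 23 (4S,5R,6S)-6-{[(6,8-dimethoxy-2-oxo-2H-chromen-7-yl)oxy]methyl}-5-ethenyl-5-methyl-4-[2-(2-methyl-1,3-dioxolan-2-yl)propan-2-yl]cyclohex-1-en-1-yl trifluoromethanesulfonate
Product: 25 (4S,5R,6S)-6-{[(6,8-dimethoxy-2-oxo-2H-chromen-7-yl)oxy]methyl}-5-formyl-5-methyl-4-[2-(2-methyl-1,3-dioxolan-2-yl)propan-2-yl]cyclohex-1-en-1-yl trifluoromethanesulfonate, via vicinal diol 24 (not isolated)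
Conditions: OsO4 (0.05 equiv), NaIO4 (4 equiv), 2,6-lutidine (2 equiv), dioxane/H2O 3:1, rt
Reagents that add atoms: osmium tetroxide O=[Os](=O)(=O)=O; sodium periodate [Na+].[O-]I(=O)(=O)=O
Why: Lemieux–Johnson oxidation; OsO4 should choose the terminal vinyl group because the enol triflate alkene and the coumarin C3=C4 bond are both electron-poor, periodate cleaves the diol to the C1 aldehyde, and an aldehyde on quaternary C10 cannot epimerise.

Step 12
Reactants: 25 (4S,5R,6S)-6-{[(6,8-dimethoxy-2-oxo-2H-chromen-7-yl)oxy]methyl}-5-formyl-5-methyl-4-[2-(2-methyl-1,3-dioxolan-2-yl)propan-2-yl]cyclohex-1-en-1-yl trifluoromethanesulfonate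
Product: 26 (1R,2S,6S)-2-{[(6,8-dimethoxy-2-oxo-2H-chromen-7-yl)oxy]methyl}-1,3-dimethyl-6-[2-(2-methyl-1,3-dioxolan-2-yl)propan-2-yl]cyclohex-3-ene-1-carbaldehyde
Conditions: SnMe4 (4 equiv), Pd(PPh3)4 (0.1 equiv), LiCl (4 equiv), DMF, 80 °C
Reagents that add atoms: tetramethylstannane C[Sn](C)(C)C
Why: Stille cross-coupling of an enol triflate; zerovalent palladium inserts into C8–OTf, chloride exchange and methyl transfer from tin are followed by reductive elimination, which installs the C8 methyl with the double bond fixed at C7=C8 under neutral conditions that tolerate aldehyde, lactone and ketal.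

Step 13
Reactants: 26 (1R,2S,6S)-2-{[(6,8-dimethoxy-2-oxo-2H-chromen-7-yl)oxy]methyl}-1,3-dimethyl-6-[2-(2-methyl-1,3-dioxolan-2-yl)propan-2-yl]cyclohex-3-ene-1-carbaldehyde
Product: 27 (1R,2S,6S)-2-{[(6,8-dimethoxy-2-oxo-2H-chromen-7-yl)oxy]methyl}-1,3-dimethyl-6-(2-methyl-3-oxobutan-2-yl)cyclohex-3-ene-1-carbaldehyde
Conditions: pyridinium p-toluenesulfonate (0.3 equiv), acetone/H2O 4:1, 50 °C
Reagents that add atoms: water O
Why: Acid-catalysed ketal hydrolysis through the oxocarbenium ion; the crowded dioxolane should open readily at an acidity too low to protonate the C7=C8 alkene.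

Step 14
Reactants: 27 (1R,2S,6S)-2-{[(6,8-dimethoxy-2-oxo-2H-chromen-7-yl)oxy]methyl}-1,3-dimethyl-6-(2-methyl-3-oxobutan-2-yl)cyclohex-3-ene-1-carbaldehyde
Product: 29 7-{[(1S,4aS,8aR)-2,5,5,8a-tetramethyl-6-oxo-1,4,4a,5,6,8a-hexahydronaphthalen-1-yl]methoxy}-6,8-dimethoxy-2H-chromen-2-one, via β-hydroxy ketone 28 (not isolated)
Conditions: piperidine (0.3 equiv), AcOH (0.3 equiv), toluene, 4 Å molecular sieves, 80 °C
Reagents that add atoms: none
Why: Amine-salt-catalysed intramolecular aldol condensation; the C2 methyl is the only enolisable position and the C1 aldehyde the only electrophile, C1 and C4 are trans-diequatorial on ring B so the trans-fused ring A closes, and coumarins tolerate piperidinium acetate, the medium in which they are commonly assembled.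

## Compound list

1 | 2-methylcyclohex-2-en-1-one | CC1=CCCCC1=O | starting material
2 | (1R)-2-methylcyclohex-2-en-1-ol | CC1=CCCC[C@H]1O | intermediate
3 | 2-methylpropanoyl chloride (isobutyryl chloride) | CC(C)C(Cl)=O | starting material
4 | (1R)-2-methylcyclohex-2-en-1-yl 2-methylpropanoate | CC1=CCCC[C@H]1OC(=O)C(C)C | intermediate
5 | lithium 2-methyl-1-{[(1R)-2-methylcyclohex-2-en-1-yl]oxy}prop-1-en-1-olate | CC1=CCCC[C@H]1OC(O[Li])=C(C)C | intermediate (not isolated)
6 | trimethyl[(2-methyl-1-{[(1R)-2-methylcyclohex-2-en-1-yl]oxy}prop-1-en-1-yl)oxy]silane | CC1=CCCC[C@H]1OC(O[Si](C)(C)C)=C(C)C | intermediate (not isolated)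
7 | trimethylsilyl 2-methyl-2-[(1S)-2-methylcyclohex-2-en-1-yl]propanoate | CC1=CCCC[C@@H]1C(C)(C)C(=O)O[Si](C)(C)C | intermediate (not isolated)
8 | 2-methyl-2-[(1S)-2-methylcyclohex-2-en-1-yl]propanoic acid | CC1=CCCC[C@@H]1C(C)(C)C(=O)O | intermediate
9 | lithium 2-methyl-2-[(1S)-2-methylcyclohex-2-en-1-yl]propanoate | CC1=CCCC[C@@H]1C(C)(C)C(=O)O[Li] | intermediate (not isolated)
10 | dilithium 3-methyl-3-[(1S)-2-methylcyclohex-2-en-1-yl]butane-2,2-bis(olate) | CC1=CCCC[C@@H]1C(C)(C)C(C)(O[Li])O[Li] | intermediate (not isolated)
11 | 3-methyl-3-[(1S)-2-methylcyclohex-2-en-1-yl]butan-2-one | CC1=CCCC[C@@H]1C(C)(C)C(C)=O | intermediate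
12 | 2-methyl-2-{2-[(1S)-2-methylcyclohex-2-en-1-yl]propan-2-yl}-1,3-dioxolane | CC1=CCCC[C@@H]1C(C)(C)C2(C)OCCO2 | intermediate
13 | (4S)-3-methyl-4-[2-(2-methyl-1,3-dioxolan-2-yl)propan-2-yl]cyclohex-2-en-1-one | CC1=CC(=O)CC[C@@H]1C(C)(C)C2(C)OCCO2 | intermediate
14 | 7-hydroxy-6,8-dimethoxy-2H-chromen-2-one (isofraxidin) | COc1cc2ccc(=O)oc2c(OC)c1O | starting material
15 | chloromethyl methyl sulfide | CSCCl | starting material
16 | sodium 6,8-dimethoxy-2-oxo-2H-chromen-7-olate | COc1cc2ccc(=O)oc2c(OC)c1[O-].[Na+] | intermediate (not isolated)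
17 | 6,8-dimethoxy-7-[(methylsulfanyl)methoxy]-2H-chromen-2-one | COc1cc2ccc(=O)oc2c(OC)c1OCSC | intermediate
18 | 7-(chloromethoxy)-6,8-dimethoxy-2H-chromen-2-one | COc1cc2ccc(=O)oc2c(OC)c1OCCl | intermediate
19 | vinylmagnesium bromide | C=C[Mg]Br | starting material
20 | bromomagnesium (3R,4S)-3-ethenyl-3-methyl-4-[2-(2-methyl-1,3-dioxolan-2-yl)propan-2-yl]cyclohex-1-en-1-olate | C=C[C@@]1(C)C=C(O[Mg]Br)CC[C@@H]1C(C)(C)C2(C)OCCO2 | intermediate (not isolated)
21 | (2S,3R,4S)-2-{[(6,8-dimethoxy-2-oxo-2H-chromen-7-yl)oxy]methyl}-3-ethenyl-3-methyl-4-[2-(2-methyl-1,3-dioxolan-2-yl)propan-2-yl]cyclohexan-1-one | COc1cc2ccc(=O)oc2c(OC)c1OC[C@H]1C(=O)CC[C@H](C(C)(C)C2(C)OCCO2)[C@@]1(C)C=C | intermediate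
22 | potassium (4S,5R,6S)-6-{[(6,8-dimethoxy-2-oxo-2H-chromen-7-yl)oxy]methyl}-5-ethenyl-5-methyl-4-[2-(2-methyl-1,3-dioxolan-2-yl)propan-2-yl]cyclohex-1-en-1-olate | COc1cc2ccc(=O)oc2c(OC)c1OC[C@H]1C(O[K])=CC[C@H](C(C)(C)C2(C)OCCO2)[C@@]1(C)C=C | intermediate (not isolated)
23 | (4S,5R,6S)-6-{[(6,8-dimethoxy-2-oxo-2H-chromen-7-yl)oxy]methyl}-5-ethenyl-5-methyl-4-[2-(2-methyl-1,3-dioxolan-2-yl)propan-2-yl]cyclohex-1-en-1-yl trifluoromethanesulfonate | COc1cc2ccc(=O)oc2c(OC)c1OC[C@H]1C(OS(=O)(=O)C(F)(F)F)=CC[C@H](C(C)(C)C2(C)OCCO2)[C@@]1(C)C=C | intermediate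
24 | (4S,5R,6S)-5-(1,2-dihydroxyethyl)-6-{[(6,8-dimethoxy-2-oxo-2H-chromen-7-yl)oxy]methyl}-5-methyl-4-[2-(2-methyl-1,3-dioxolan-2-yl)propan-2-yl]cyclohex-1-en-1-yl trifluoromethanesulfonate (both carbinol epimers) | COc1cc2ccc(=O)oc2c(OC)c1OC[C@H]1C(OS(=O)(=O)C(F)(F)F)=CC[C@H](C(C)(C)C2(C)OCCO2)[C@@]1(C)C(O)CO | intermediate (not isolated)
25 | (4S,5R,6S)-6-{[(6,8-dimethoxy-2-oxo-2H-chromen-7-yl)oxy]methyl}-5-formyl-5-methyl-4-[2-(2-methyl-1,3-dioxolan-2-yl)propan-2-yl]cyclohex-1-en-1-yl trifluoromethanesulfonate | COc1cc2ccc(=O)oc2c(OC)c1OC[C@H]1C(OS(=O)(=O)C(F)(F)F)=CC[C@H](C(C)(C)C2(C)OCCO2)[C@@]1(C)C=O | intermediate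
26 | (1R,2S,6S)-2-{[(6,8-dimethoxy-2-oxo-2H-chromen-7-yl)oxy]methyl}-1,3-dimethyl-6-[2-(2-methyl-1,3-dioxolan-2-yl)propan-2-yl]cyclohex-3-ene-1-carbaldehyde | COc1cc2ccc(=O)oc2c(OC)c1OC[C@H]1C(C)=CC[C@H](C(C)(C)C2(C)OCCO2)[C@@]1(C)C=O | intermediate
27 | (1R,2S,6S)-2-{[(6,8-dimethoxy-2-oxo-2H-chromen-7-yl)oxy]methyl}-1,3-dimethyl-6-(2-methyl-3-oxobutan-2-yl)cyclohex-3-ene-1-carbaldehyde | COc1cc2ccc(=O)oc2c(OC)c1OC[C@H]1C(C)=CC[C@H](C(C)(C)C(C)=O)[C@@]1(C)C=O | intermediate
28 | 7-{[(1S,4aS,8aR)-8-hydroxy-2,5,5,8a-tetramethyl-6-oxo-1,4,4a,5,6,7,8,8a-octahydronaphthalen-1-yl]methoxy}-6,8-dimethoxy-2H-chromen-2-one (either C8 carbinol epimer) | COc1cc2ccc(=O)oc2c(OC)c1OC[C@H]1C(C)=CC[C@@H]2C(C)(C)C(=O)CC(O)[C@]21C | intermediate (not isolated)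
29 | 7-{[(1S,4aS,8aR)-2,5,5,8a-tetramethyl-6-oxo-1,4,4a,5,6,8a-hexahydronaphthalen-1-yl]methoxy}-6,8-dimethoxy-2H-chromen-2-one | COc1cc2ccc(=O)oc2c(OC)c1OC[C@H]1C(C)=CC[C@@H]2C(C)(C)C(=O)C=C[C@]21C | target

## Step count and least certain steps

Total: 14 steps. Longest linear sequence: 12 steps (steps 1–6 and 9–14); steps 7–8 are a two-step side branch to 18.

**Step 9 (key step).** Three things may go wrong.
- Addition at the crowded β-carbon may be slow under catalytic copper, so that 1,2-attack or γ-deprotonation competes.
- The magnesium enolate may react sluggishly with 18, which is a less common enolate electrophile than an alkoxymethyl chloride. That would give time for O-alkylation, proton exchange with the product, or loss of aryloxide.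
- Facial selectivity at C9 may erode if the enolate conformers react at comparable rates.

The fallback separates the two events. It sets out from 13: the same cuprate addition is run with Me3SiCl as accelerator and trap, and the silyl enol ether F1 is isolated. MeLi in THF at 0 °C then releases the salt-free lithium enolate F2, which is alkylated with 18 in THF/DMPU at −78 °C and rejoins the route at 21.

**Step 10.** The potassium enolate may equilibrate towards C9 during its lifetime; this would expel the aryloxide or give the regioisomeric triflate, and the amide base may also attack the lactone. The fallback avoids a free enolate and sets out from 21. LiN(SiMe3)2 is added to 21 premixed with Me3SiCl at −78 °C, so that the kinetic enolate is silylated as it forms, giving the silyl enol ether F3. CsF and PhNTf2 in dimethoxyethane then convert F3 into the triflate, rejoining the route at 23.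

**Step 11.** Osmylation of a vinyl group on a quaternary carbon flanked by two substituted carbons may be slow enough for the coumarin C3=C4 bond to be dihydroxylated and cleaved. The fallback sets out from 23 and changes the oxidant class: ozone in CH2Cl2 at −78 °C, titrated with an indicator dye, should give the ozonide F4 at the vinyl group only. Reduction with Me2S rejoins the route at 25.

**Step 6.** Oxidation may be unselective (attack at the ring methyl, transposed products) or incomplete at the methylene next to the crowded ring. The fallback sets out from 12 and installs the oxygen by addition instead of C–H abstraction: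
- 3-chloroperbenzoic acid gives the epoxide F5;
- PhSeNa (from (PhSe)2 and NaBH4) opens it at the less substituted C9 to the hydroxy selenide F6;
- H2O2 gives the selenoxide F7, whose syn-elimination can only go towards C8 and yields the tertiary allylic alcohol F8;
- pyridinium chlorochromate effects the oxidative 1,3-transposition of F8, rejoining the route at 13.

**Step 14.** Bond formation between the hindered aldehyde and the methyl ketone may be slow, or the sequence may stop at the β-hydroxy ketone, because water is lost reluctantly from a carbinol next to a quaternary centre under weak-acid conditions. The fallback sets out from 28, isolated at that stage. MeSO2Cl/Et3N gives the mesylate F9, and 1,8-diazabicyclo[5.4.0]undec-7-ene eliminates it to the enone, rejoining the route at 29.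

## Further compounds

F1 | step 9 | {[(3R,4S)-3-ethenyl-3-methyl-4-[2-(2-methyl-1,3-dioxolan-2-yl)propan-2-yl]cyclohex-1-en-1-yl]oxy}trimethylsilane | C=C[C@@]1(C)C=C(O[Si](C)(C)C)CC[C@@H]1C(C)(C)C2(C)OCCO2
F2 | step 9 | lithium (3R,4S)-3-ethenyl-3-methyl-4-[2-(2-methyl-1,3-dioxolan-2-yl)propan-2-yl]cyclohex-1-en-1-olate | C=C[C@@]1(C)C=C(O[Li])CC[C@@H]1C(C)(C)C2(C)OCCO2
F3 | step 10 | 7-({(1S,5S,6R)-6-ethenyl-6-methyl-5-[2-(2-methyl-1,3-dioxolan-2-yl)propan-2-yl]-2-[(trimethylsilyl)oxy]cyclohex-2-en-1-yl}methoxy)-6,8-dimethoxy-2H-chromen-2-one | COc1cc2ccc(=O)oc2c(OC)c1OC[C@H]1C(O[Si](C)(C)C)=CC[C@H](C(C)(C)C2(C)OCCO2)[C@@]1(C)C=C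
F4 | step 11 | (4S,5R,6S)-6-{[(6,8-dimethoxy-2-oxo-2H-chromen-7-yl)oxy]methyl}-5-methyl-4-[2-(2-methyl-1,3-dioxolan-2-yl)propan-2-yl]-5-(1,2,4-trioxolan-3-yl)cyclohex-1-en-1-yl trifluoromethanesulfonate | COc1cc2ccc(=O)oc2c(OC)c1OC[C@H]1C(OS(=O)(=O)C(F)(F)F)=CC[C@H](C(C)(C)C2(C)OCCO2)[C@@]1(C)C1OCOO1
F5 | step 6 | 2-methyl-2-{2-[(2R)-1-methyl-7-oxabicyclo[4.1.0]heptan-2-yl]propan-2-yl}-1,3-dioxolane (epoxide expected anti to the side chain) | CC12OC1CCC[C@@H]2C(C)(C)C1(C)OCCO1
F6 | step 6 | (2R)-1-methyl-2-[2-(2-methyl-1,3-dioxolan-2-yl)propan-2-yl]-6-(phenylselanyl)cyclohexan-1-ol (hydroxyl and selenium trans) | CC1(O)C([Se]c2ccccc2)CCC[C@@H]1C(C)(C)C3(C)OCCO3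
F7 | step 6 | (2R)-1-methyl-2-[2-(2-methyl-1,3-dioxolan-2-yl)propan-2-yl]-6-(phenylseleninyl)cyclohexan-1-ol | CC1(O)C([Se](=O)c2ccccc2)CCC[C@@H]1C(C)(C)C3(C)OCCO3
F8 | step 6 | (6R)-1-methyl-6-[2-(2-methyl-1,3-dioxolan-2-yl)propan-2-yl]cyclohex-2-en-1-ol | CC1(O)C=CCC[C@@H]1C(C)(C)C2(C)OCCO2
F9 | step 14 | (4aS,8S,8aR)-8-{[(6,8-dimethoxy-2-oxo-2H-chromen-7-yl)oxy]methyl}-4,4,7,8a-tetramethyl-3-oxo-1,2,3,4,4a,5,8,8a-octahydronaphthalen-1-yl methanesulfonate (either C1 epimer) | COc1cc2ccc(=O)oc2c(OC)c1OC[C@H]1C(C)=CC[C@@H]2C(C)(C)C(=O)CC(OS(C)(=O)=O)[C@]21C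
A1 | alternative 1 | 2-hydroxy-3,5-dimethoxy-4-(terpenylmethoxy)benzaldehyde diethyl acetal, the C3 ketone of the terpenyl unit as its ethylene ketal | CCOC(OCC)c1cc(OC)c(OC[C@H]2C(C)=CC[C@@H]3C(C)(C)C4(OCCO4)C=C[C@]32C)c(OC)c1O
A2 | alternative 1 | 4-(3,3-diethoxyprop-1-en-1-yl)-2,4-dimethoxy-3-(terpenylmethoxy)cyclobut-2-en-1-one, same ketal-protected terpenyl unit | CCOC(OCC)C=CC1(OC)C(OC[C@H]2C(C)=CC[C@@H]3C(C)(C)C4(OCCO4)C=C[C@]32C)=C(OC)C1=O
A3 | alternative 2 | 7-{[(1S,4aS,8aR)-2,5,5,8a-tetramethyl-6-oxo-1,4,4a,5,6,7,8,8a-octahydronaphthalen-1-yl]methoxy}-6,8-dimethoxy-2H-chromen-2-one | COc1cc2ccc(=O)oc2c(OC)c1OC[C@H]1C(C)=CC[C@@H]2C(C)(C)C(=O)CC[C@]21C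
A4 | alternative 2 | 7-({2-[2-(3-iodobut-2-en-1-yl)-1,3,3-trimethyl-4-oxocyclohexyl]ethenyl}oxy)-6,8-dimethoxy-2H-chromen-2-one, ring stereocentres as in A3 | COc1cc2ccc(=O)oc2c(OC)c1OC=C[C@]1(C)CCC(=O)C(C)(C)[C@H]1CC=C(C)I
A5 | alternative 3 | (1R,2S,6S)-2-{[(6,8-dimethoxy-2-oxo-2H-chromen-7-yl)oxy]methyl}-1,3-dimethyl-6-(2-methyl-3-oxobutan-2-yl)cyclohex-3-ene-1-carbaldehyde | COc1cc2ccc(=O)oc2c(OC)c1OC[C@H]1C(C)=CC[C@H](C(C)(C)C(C)=O)[C@@]1(C)C=O
A6 | alternative 3 | (2E)-2,4,4-trimethyl-5-oxohex-2-enal | O=C/C(C)=C/C(C)(C)C(C)=O
A7 | alternative 3 | 6,8-dimethoxy-7-{[(2E)-3-methylpenta-2,4-dien-1-yl]oxy}-2H-chromen-2-one | COc1cc2ccc(=O)oc2c(OC)c1OC/C=C(\C)C=C
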